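Ring A is built last, on a finished ring C. In ring A the oxygens on C5, C7 and C8a alternate with C6–H, the C8 side chain and the acyl-bearing C4a, and C4a/C8a are the α- and β-carbons of the ring C enone, with O1 already on C8a. A 4-alkyl-1-methoxy-1,3-bis(silyloxy)diene (C5 to C8 plus the complete side chain) is therefore annulated onto the (S)-5-bromo-2-aryl-2,3-dihydropyran-4-one: one operation forms C8–C8a and C4a–C5, and loss of methanol and HBr leaves the 5,7-dihydroxy-8-alkylflavanone, so a 6-alkyl isomer cannot arise. All hydroxyl protection is silyl, which reduces the end game to one fluoride step.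

Key step: step 12

Assumption: the (S,S)-configured chromium salen catalyst is taken to give the (2S)-cycloadduct, by analogy with simple aryl aldehydes; if 6 proves to be the (2R)-antipode, the mirror-image catalyst is used.
Assumption: 1 and 7 are bought as catalogue compounds.

Step 1
Reactants: 1 4-hydroxy-2-methoxybenzaldehyde
Product: 2 4-(tert-butyldimethylsilyloxy)-2-methoxybenzaldehyde
Conditions: TBSCl, imidazole, DMF, rt
Reagents that add atoms: tert-butyldimethylsilyl chloride, CC(C)(C)[Si](C)(C)Cl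
Why: Imidazole-promoted silylation of a phenol; the aryl silyl ether survives Lewis acids, NBS and amines and leaves with fluoride, so no acid is needed near the acid-labile 2,4-dioxygenated benzylic C2–O1 bond later on.

Step 2
Reactants: 2 4-(tert-butyldimethylsilyloxy)-2-methoxybenzaldehyde; 3 Danishefsky's diene
Product: 6 (S)-5-bromo-2-[4-(tert-butyldimethylsilyloxy)-2-methoxyphenyl]-2,3-dihydro-4H-pyran-4-one, via cycloadduct 4 (not isolated), via bromoketone 5 (not isolated)
Conditions: [Cr((S,S)-salen)]BF4 (5 mol %; salen = N,N′-bis(3,5-di-tert-butylsalicylidene)cyclohexane-1,2-diaminate), 4 Å MS, t-BuOMe, −30 °C; then NBS, THF, −78 °C; then Et3N, 0 °C to rt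
Reagents that add atoms: N-bromosuccinimide, O=C1CCC(=O)N1Br
Why: Hetero-Diels–Alder reaction of an aldehyde with Danishefsky's diene under chiral chromium salen catalysis, which stops at the true cycloadduct 4 and sets C2 by catalyst control (one face of the bound aldehyde is shielded by the ligand); the silyl enol ether of 4 is by far the most nucleophilic site and takes bromine from NBS at the carbon that becomes C5, and Et3N then expels methanol by E1cB, so the electron-rich ring B is never exposed to electrophilic bromination of the much less nucleophilic vinylogous ester.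

Step 3
Reactants: 7 (S)-3-bromo-2-methylpropan-1-ol
Product: 8 (S)-(3-bromo-2-methylpropoxy)(tert-butyl)dimethylsilane
Conditions: TBSCl, imidazole, CH2Cl2, 0 °C to rt
Reagents that add atoms: tert-butyldimethylsilyl chloride, CC(C)(C)[Si](C)(C)Cl
Why: Standard silylation of a primary alcohol; a silyl ether is chosen because it comes off with fluoride, whereas an aliphatic acetal would need acid strong enough to endanger the alkene and C2.

Step 4
Reactants: 8 (S)-(3-bromo-2-methylpropoxy)(tert-butyl)dimethylsilane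
Product: 10 (R)-4-(tert-butyldimethylsilyloxy)-3-methylbutanoic acid, via Grignard reagent 9 (not isolated)
Conditions: Mg, cat. I2, THF, reflux; then CO2 (g), −20 °C to rt; cold 0.5 M HCl
Reagents that add atoms: carbon dioxide, O=C=O; magnesium, [Mg] (stays in intermediate 9 only)
Why: Grignard formation and carboxylation add the carbon that becomes the benzylic CH2 (C1'') of the side chain without touching the methyl-bearing stereocentre, which comes from the chiral pool.

Step 5
Reactants: 10 (R)-4-(tert-butyldimethylsilyloxy)-3-methylbutanoic acid; 11 (S)-4-benzyl-2-oxazolidinone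
Product: 13 (S)-4-benzyl-3-[(R)-4-(tert-butyldimethylsilyloxy)-3-methylbutanoyl]oxazolidin-2-one, via mixed anhydride 12 (not isolated)
Conditions: t-BuCOCl, Et3N, THF, −20 to 0 °C; then 11, LiCl, rt
Reagents that add atoms: pivaloyl chloride, CC(C)(C)C(=O)Cl (stays in intermediate 12 only)
Why: Mixed-anhydride N-acylation of the Evans auxiliary under LiCl/Et3N, a standard loading that avoids an acid chloride next to the silyl ether.

Step 6
Reactants: 13 (S)-4-benzyl-3-[(R)-4-(tert-butyldimethylsilyloxy)-3-methylbutanoyl]oxazolidin-2-one; 14 prenyl bromide (1-bromo-3-methylbut-2-ene)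
Product: 16 (S)-4-benzyl-3-[(2S,3R)-4-(tert-butyldimethylsilyloxy)-3-methyl-2-(3-methylbut-2-en-1-yl)butanoyl]oxazolidin-2-one, via sodium enolate 15 (not isolated)
Conditions: NaN(SiMe3)2, THF, −78 °C; then 14, −78 to −40 °C
Reagents that add atoms: sodium bis(trimethylsilyl)amide, C[Si](C)(C)N([Na])[Si](C)(C)C (sodium stays in intermediate 15 only)
Why: Evans asymmetric alkylation: the chelated Z sodium enolate is attacked by the reactive allylic bromide on the face away from the benzyl group, which sets the prenyl-bearing centre (future C2'') under auxiliary control with the existing methyl centre as a spectator.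

Step 7
Reactants: 16 (S)-4-benzyl-3-[(2S,3R)-4-(tert-butyldimethylsilyloxy)-3-methyl-2-(3-methylbut-2-en-1-yl)butanoyl]oxazolidin-2-one
Product: 17 (2S,3R)-4-(tert-butyldimethylsilyloxy)-3-methyl-2-(3-methylbut-2-en-1-yl)butan-1-ol
Conditions: LiBH4, MeOH (1 equiv), Et2O, 0 °C
Reagents that add atoms: none
Why: Reductive cleavage of the N-acyl oxazolidinone to the primary alcohol, which spares the trisubstituted alkene and the silyl ether and does not epimerise the α-centre.

Step 8
Reactants: 17 (2S,3R)-4-(tert-butyldimethylsilyloxy)-3-methyl-2-(3-methylbut-2-en-1-yl)butan-1-ol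
Product: 18 tert-butyl{[(2R,3S)-3-(iodomethyl)-2,6-dimethylhept-5-en-1-yl]oxy}dimethylsilane
Conditions: I2, PPh3, imidazole, CH2Cl2, 0 °C to rt
Reagents that add atoms: iodine, II
Why: Appel-type iodination of a primary alcohol by SN2 displacement at CH2, with no stereocentre involved.

Step 9
Reactants: 18 tert-butyl{[(2R,3S)-3-(iodomethyl)-2,6-dimethylhept-5-en-1-yl]oxy}dimethylsilane; 19 methyl acetoacetate
Product: 21 methyl (6S,7R)-8-(tert-butyldimethylsilyloxy)-7-methyl-6-(3-methylbut-2-en-1-yl)-3-oxooctanoate, via dianion 20 (not isolated)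
Conditions: 19 (3 equiv), NaH, THF, 0 °C; n-BuLi, 0 °C; then 18, DMPU, 0 °C to rt; AcOH
Reagents that add atoms: sodium hydride, [Na+].[H-]; n-butyllithium, [Li]CCCC (metal ions stay in intermediate 20 only)
Why: γ-Alkylation of the acetoacetate dianion, which reacts at its terminal carbon with primary iodides and installs the whole β-keto ester in one step.

Step 10
Reactants: 21 methyl (6S,7R)-8-(tert-butyldimethylsilyloxy)-7-methyl-6-(3-methylbut-2-en-1-yl)-3-oxooctanoate
Product: 22 methyl (6S,7R)-8-(tert-butyldimethylsilyloxy)-7-methyl-6-(3-methylbut-2-en-1-yl)-3-(trimethylsilyloxy)oct-2-enoate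
Conditions: Me3SiCl, Et3N, toluene, rt
Reagents that add atoms: chlorotrimethylsilane, C[Si](C)(C)Cl
Why: O-Silylation of the β-keto ester enol, the first half of the standard two-step preparation of 1,3-bis(silyloxy)-1,3-dienes.

Step 11
Reactants: 22 methyl (6S,7R)-8-(tert-butyldimethylsilyloxy)-7-methyl-6-(3-methylbut-2-en-1-yl)-3-(trimethylsilyloxy)oct-2-enoate
Product: 24 (6R,7R)-8-(tert-butyldimethylsilyloxy)-1-methoxy-7-methyl-6-(3-methylbut-2-en-1-yl)-1,3-bis(trimethylsilyloxy)octa-1,3-diene, via lithium dienolate 23 (not isolated)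
Conditions: LiN(i-Pr)2, THF, −78 °C; then Me3SiCl, −78 to 0 °C; filtration under argon, no aqueous work-up
Reagents that add atoms: chlorotrimethylsilane, C[Si](C)(C)Cl; lithium diisopropylamide, CC(C)N([Li])C(C)C (lithium stays in intermediate 23 only)
Why: γ-Deprotonation of the silyl enol ether ester and O-silylation of the dienolate, the standard second half of the preparation of 4-alkyl-1-methoxy-1,3-bis(trimethylsilyloxy)-1,3-dienes.

Step 12
Reactants: 6 (S)-5-bromo-2-[4-(tert-butyldimethylsilyloxy)-2-methoxyphenyl]-2,3-dihydro-4H-pyran-4-one; 24 (6R,7R)-8-(tert-butyldimethylsilyloxy)-1-methoxy-7-methyl-6-(3-methylbut-2-en-1-yl)-1,3-bis(trimethylsilyloxy)octa-1,3-diene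
Product: 27 (2S)-2-[4-(tert-butyldimethylsilyloxy)-2-methoxyphenyl]-8-[(2R,3R)-4-(tert-butyldimethylsilyloxy)-3-methyl-2-(3-methylbut-2-en-1-yl)butyl]-5,7-dihydroxy-2,3-dihydro-4H-chromen-4-one, via cycloadduct 25 (not isolated), via bromotriketone 26 (not isolated)
Conditions: 24 (2.5 equiv), toluene, 85 °C, sealed tube; then MeOH, Et3N, 0 °C to rt; AcOH
Reagents that add atoms: none
Why: Proposed new method: diene 24 should add to bromoenone 6 as in a polar Diels–Alder reaction, its terminal carbon (future C8) bonding to the β-carbon C8a that carries O1 and its ketene-acetal carbon (future C5) to the brominated α-carbon C4a; whether the bonds form in concert or as a Mukaiyama–Michael addition followed by collapse of the enol(ate) at C4a onto the dioxycarbenium carbon (6-exo-trig, enol-exo), the same cis-fused adduct 25 results and ring A is the one ring closed. Methanolysis unmasks the C5 and C7 carbonyls (26), triethylamine removes HBr across C4a–C8a (directly, or after reversible oxa-Michael epimerisation at C8a) and enolisation gives the aromatic 5,7-diol, so the bromine supplies the oxidation level and no oxidant meets the phenols or the alkene. The closest known reaction types are the benzannulations of 1,3-bis(silyloxy)-1,3-dienes with 3-substituted chromones and with 3-silyloxy-enones, and the cycloadditions of such dienes to halogenated quinones that aromatise by loss of HX. No stereocentre is formed (those made in passing at C4a, C5, C8 and C8a vanish on aromatisation), and C2 is kept because C3 never meets more than a brief, weak amine base. The step needs the orientation of the diene, which the matched polarity of the two partners secures so that the chain can only end at C8, and it needs C4a–C5 closure to win over attack of the central diene carbon on C4=O, which the low electrophilicity of the vinylogous-ester carbonyl and the base-free thermal first stage are meant to secure.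

Step 13
Reactants: 27 (2S)-2-[4-(tert-butyldimethylsilyloxy)-2-methoxyphenyl]-8-[(2R,3R)-4-(tert-butyldimethylsilyloxy)-3-methyl-2-(3-methylbut-2-en-1-yl)butyl]-5,7-dihydroxy-2,3-dihydro-4H-chromen-4-one
Product: 28 (2S)-5,7-dihydroxy-2-(4-hydroxy-2-methoxyphenyl)-8-[(2R,3R)-4-hydroxy-3-methyl-2-(3-methylbut-2-en-1-yl)butyl]-2,3-dihydro-4H-chromen-4-one
Conditions: HF·pyridine, pyridine, THF, 0 °C to rt
Reagents that add atoms: none
Why: Fluoride cleavage of the aryl and the primary alkyl silyl ethers under buffered, non-basic and only weakly acidic conditions, which spares the trisubstituted alkene, the enolisable C3 and the benzylic C2–O1 bond.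

Compound list
1 | 4-hydroxy-2-methoxybenzaldehyde | COc1cc(O)ccc1C=O | starting material
2 | 4-(tert-butyldimethylsilyloxy)-2-methoxybenzaldehyde | COc1cc(O[Si](C)(C)C(C)(C)C)ccc1C=O | intermediate
3 | Danishefsky's diene, (E)-1-methoxy-3-(trimethylsilyloxy)buta-1,3-diene | CO/C=C/C(=C)O[Si](C)(C)C | starting material
4 | cycloadduct, (6S)-6-[4-(tert-butyldimethylsilyloxy)-2-methoxyphenyl]-2-methoxy-4-(trimethylsilyloxy)-5,6-dihydro-2H-pyran (C2 not defined) | COc1cc(O[Si](C)(C)C(C)(C)C)ccc1[C@@H]1CC(O[Si](C)(C)C)=CC(OC)O1 | intermediate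
5 | bromoketone, (6S)-3-bromo-6-[4-(tert-butyldimethylsilyloxy)-2-methoxyphenyl]-2-methoxytetrahydro-4H-pyran-4-one (C2, C3 not defined) | COc1cc(O[Si](C)(C)C(C)(C)C)ccc1[C@@H]1CC(=O)C(Br)C(OC)O1 | intermediate
6 | (S)-5-bromo-2-[4-(tert-butyldimethylsilyloxy)-2-methoxyphenyl]-2,3-dihydro-4H-pyran-4-one | COc1cc(O[Si](C)(C)C(C)(C)C)ccc1[C@@H]1CC(=O)C(Br)=CO1 | intermediate
7 | (S)-3-bromo-2-methylpropan-1-ol | BrC[C@@H](C)CO | starting material
8 | (S)-(3-bromo-2-methylpropoxy)(tert-butyl)dimethylsilane | BrC[C@@H](C)CO[Si](C)(C)C(C)(C)C | intermediate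
9 | Grignard reagent, [(S)-3-(tert-butyldimethylsilyloxy)-2-methylpropyl]magnesium bromide | Br[Mg]C[C@@H](C)CO[Si](C)(C)C(C)(C)C | intermediate
10 | (R)-4-(tert-butyldimethylsilyloxy)-3-methylbutanoic acid | OC(=O)C[C@@H](C)CO[Si](C)(C)C(C)(C)C | intermediate
11 | (S)-4-benzyl-2-oxazolidinone | O=C1N[C@@H](Cc2ccccc2)CO1 | starting material
12 | mixed anhydride, (R)-4-(tert-butyldimethylsilyloxy)-3-methylbutanoic pivalic anhydride | CC(C)(C)C(=O)OC(=O)C[C@@H](C)CO[Si](C)(C)C(C)(C)C | intermediate
13 | (S)-4-benzyl-3-[(R)-4-(tert-butyldimethylsilyloxy)-3-methylbutanoyl]oxazolidin-2-one | O=C1OC[C@H](Cc2ccccc2)N1C(=O)C[C@@H](C)CO[Si](C)(C)C(C)(C)C | intermediate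
14 | prenyl bromide, 1-bromo-3-methylbut-2-ene | CC(C)=CCBr | starting material
15 | sodium (Z)-enolate of 13 | O=C1OC[C@H](Cc2ccccc2)N1C(/[O-])=C/[C@@H](C)CO[Si](C)(C)C(C)(C)C.[Na+] | intermediate
16 | (S)-4-benzyl-3-[(2S,3R)-4-(tert-butyldimethylsilyloxy)-3-methyl-2-(3-methylbut-2-en-1-yl)butanoyl]oxazolidin-2-one | O=C1OC[C@H](Cc2ccccc2)N1C(=O)[C@@H](CC=C(C)C)[C@@H](C)CO[Si](C)(C)C(C)(C)C | intermediate
17 | (2S,3R)-4-(tert-butyldimethylsilyloxy)-3-methyl-2-(3-methylbut-2-en-1-yl)butan-1-ol | OC[C@@H](CC=C(C)C)[C@@H](C)CO[Si](C)(C)C(C)(C)C | intermediate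
18 | tert-butyl{[(2R,3S)-3-(iodomethyl)-2,6-dimethylhept-5-en-1-yl]oxy}dimethylsilane | IC[C@@H](CC=C(C)C)[C@@H](C)CO[Si](C)(C)C(C)(C)C | intermediate
19 | methyl acetoacetate | CC(=O)CC(=O)OC | starting material
20 | dianion of methyl acetoacetate (sodium lithium salt) | [Na+].[Li+].[CH2-]C(=O)[CH-]C(=O)OC | intermediate
21 | methyl (6S,7R)-8-(tert-butyldimethylsilyloxy)-7-methyl-6-(3-methylbut-2-en-1-yl)-3-oxooctanoate | COC(=O)CC(=O)CC[C@@H](CC=C(C)C)[C@@H](C)CO[Si](C)(C)C(C)(C)C | intermediate
22 | methyl (6S,7R)-8-(tert-butyldimethylsilyloxy)-7-methyl-6-(3-methylbut-2-en-1-yl)-3-(trimethylsilyloxy)oct-2-enoate (alkene geometry immaterial) | COC(=O)C=C(O[Si](C)(C)C)CC[C@@H](CC=C(C)C)[C@@H](C)CO[Si](C)(C)C(C)(C)C | intermediate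
23 | lithium dienolate of 22 | [Li+].[O-]C(OC)=CC(O[Si](C)(C)C)=CC[C@@H](CC=C(C)C)[C@@H](C)CO[Si](C)(C)C(C)(C)C | intermediate
24 | (6R,7R)-8-(tert-butyldimethylsilyloxy)-1-methoxy-7-methyl-6-(3-methylbut-2-en-1-yl)-1,3-bis(trimethylsilyloxy)octa-1,3-diene (alkene geometry immaterial) | COC(O[Si](C)(C)C)=CC(O[Si](C)(C)C)=CC[C@@H](CC=C(C)C)[C@@H](C)CO[Si](C)(C)C(C)(C)C | intermediate
25 | cycloadduct, (2S)-4a-bromo-5-methoxy-5,7-bis(trimethylsilyloxy)-2,3,4a,5,8,8a-hexahydro-4H-chromen-4-one carrying the aryl group of 6 at C2 and the side chain of 24 at C8 (C4a, C5, C8, C8a not defined) | COc1cc(O[Si](C)(C)C(C)(C)C)ccc1[C@@H]1CC(=O)C2(Br)C(O1)C(C[C@@H](CC=C(C)C)[C@@H](C)CO[Si](C)(C)C(C)(C)C)C(O[Si](C)(C)C)=CC2(OC)O[Si](C)(C)C | intermediate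
26 | bromotriketone, (2S)-4a-bromo-hexahydro-2H-chromene-4,5,7-trione with the same C2 and C8 substituents (C4a, C8, C8a not defined) | COc1cc(O[Si](C)(C)C(C)(C)C)ccc1[C@@H]1CC(=O)C2(Br)C(O1)C(C[C@@H](CC=C(C)C)[C@@H](C)CO[Si](C)(C)C(C)(C)C)C(=O)CC2=O | intermediate
27 | (2S)-2-[4-(tert-butyldimethylsilyloxy)-2-methoxyphenyl]-8-[(2R,3R)-4-(tert-butyldimethylsilyloxy)-3-methyl-2-(3-methylbut-2-en-1-yl)butyl]-5,7-dihydroxy-2,3-dihydro-4H-chromen-4-one | COc1cc(O[Si](C)(C)C(C)(C)C)ccc1[C@@H]1CC(=O)c2c(O)cc(O)c(C[C@@H](CC=C(C)C)[C@@H](C)CO[Si](C)(C)C(C)(C)C)c2O1 | intermediate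
28 | (2S)-5,7-dihydroxy-2-(4-hydroxy-2-methoxyphenyl)-8-[(2R,3R)-4-hydroxy-3-methyl-2-(3-methylbut-2-en-1-yl)butyl]-2,3-dihydro-4H-chromen-4-one (CNP0081318.1) | COc1cc(O)ccc1[C@@H]1CC(=O)c2c(O)cc(O)c(C[C@@H](CC=C(C)C)[C@@H](C)CO)c2O1 | target

Total steps: 13. Longest linear sequence: 11 steps (7 → 8 → 10 → 13 → 16 → 17 → 18 → 21 → 22 → 24 → 27 → 28; steps 3 to 13).

Steps most likely to fail

1. Step 12 (unproven benzannulation). After the first C–C bond the second may fail to close, or the adduct may open ring C by β-elimination of O1 or pass its bromine on instead of losing HBr. The fallback uses known chemistry only, sets out from iodide 18 and aldehyde 1, and rejoins the route at 28. Commercial 1-[2-hydroxy-4,6-bis(methoxymethoxy)phenyl]ethanone is iodinated ortho to the free phenol (NIS, CH2Cl2) to 1-[2-hydroxy-3-iodo-4,6-bis(methoxymethoxy)phenyl]ethanone F1. Iodide 18 is converted with Zn dust and LiCl in THF into the alkylzinc iodide F2, which is coupled with the sodium phenoxide of F1 (NaH; Pd(OAc)2/SPhos, THF) in a Negishi reaction to give the 3-alkylated acetophenone F3. Aldehyde 1 is protected (MOMCl, i-Pr2NEt) as 2-methoxy-4-(methoxymethoxy)benzaldehyde F4. Claisen–Schmidt condensation of F3 with F4 (KOH, EtOH) gives chalcone F5, whose only free phenol sits next to the alkyl group, so that NaOAc in refluxing EtOH closes the 8-alkyl flavanone F6 as a mixture of C2 epimers. Preparative HPLC on a chiral stationary phase gives the (2S)-flavanone F7, and HCl in MeOH removes the three acetals and the silyl ether to give 28.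

2. Step 2 (one-pot cycloaddition, bromination and elimination). Facial selectivity may be insufficient with the electron-rich, ortho-substituted aldehyde, or capture of the enol ether by NBS may be incomplete so that unbrominated pyranone is carried along. The fallback sets out from 2 and 3 and rejoins at 6. A hetero-Diels–Alder reaction catalysed by Ti(OiPr)4/(S)-H8-BINOL (antipode chosen for the 2S product) with CF3CO2H work-up gives the unbrominated (S)-2-aryl-2,3-dihydro-4H-pyran-4-one F8. Pyrrolidine in THF opens the vinylogous ester by amine exchange to the δ-hydroxy enaminone F9 without breaking the C–O bond at the stereocentre. The enaminone α-carbon, now far more nucleophilic than ring B, is brominated with NBS at −78 °C to the bromo enaminone F10, and AcOH recloses the ring with loss of pyrrolidine to give 6.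

3. Step 9 (dianion alkylation). SN2 displacement at the β-branched iodide may be slow, so that E2 elimination and proton transfer compete. The fallback sets out from 18 and rejoins at 21. LiCH2CN (from MeCN and LiN(i-Pr)2, THF, −78 °C), a small and very reactive nucleophile, displaces the iodide to give nitrile F11. A Blaise reaction with the Reformatsky reagent from methyl bromoacetate and Zn (THF, reflux) gives the enamino ester F12, which cold dilute HCl hydrolyses to 21.

Further compounds
F1 | step 12 | 1-[2-hydroxy-3-iodo-4,6-bis(methoxymethoxy)phenyl]ethanone | CC(=O)c1c(O)c(I)c(OCOC)cc1OCOC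
F2 | step 12 | [(2S,3R)-4-(tert-butyldimethylsilyloxy)-3-methyl-2-(3-methylbut-2-en-1-yl)butyl]zinc iodide | I[Zn]C[C@@H](CC=C(C)C)[C@@H](C)CO[Si](C)(C)C(C)(C)C
F3 | step 12 | 1-{3-[(2R,3R)-4-(tert-butyldimethylsilyloxy)-3-methyl-2-(3-methylbut-2-en-1-yl)butyl]-2-hydroxy-4,6-bis(methoxymethoxy)phenyl}ethanone | CC(=O)c1c(O)c(C[C@@H](CC=C(C)C)[C@@H](C)CO[Si](C)(C)C(C)(C)C)c(OCOC)cc1OCOC
F4 | step 12 | 2-methoxy-4-(methoxymethoxy)benzaldehyde | COCOc1ccc(C=O)c(OC)c1
F5 | step 12 | (E)-1-{3-[(2R,3R)-4-(tert-butyldimethylsilyloxy)-3-methyl-2-(3-methylbut-2-en-1-yl)butyl]-2-hydroxy-4,6-bis(methoxymethoxy)phenyl}-3-[2-methoxy-4-(methoxymethoxy)phenyl]prop-2-en-1-one | COCOc1ccc(/C=C/C(=O)c2c(O)c(C[C@@H](CC=C(C)C)[C@@H](C)CO[Si](C)(C)C(C)(C)C)c(OCOC)cc2OCOC)c(OC)c1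
F6 | step 12 | 8-[(2R,3R)-4-(tert-butyldimethylsilyloxy)-3-methyl-2-(3-methylbut-2-en-1-yl)butyl]-2-[2-methoxy-4-(methoxymethoxy)phenyl]-5,7-bis(methoxymethoxy)-2,3-dihydro-4H-chromen-4-one (both C2 epimers) | COCOc1ccc(C2CC(=O)c3c(OCOC)cc(OCOC)c(C[C@@H](CC=C(C)C)[C@@H](C)CO[Si](C)(C)C(C)(C)C)c3O2)c(OC)c1
F7 | step 12 | (2S)-8-[(2R,3R)-4-(tert-butyldimethylsilyloxy)-3-methyl-2-(3-methylbut-2-en-1-yl)butyl]-2-[2-methoxy-4-(methoxymethoxy)phenyl]-5,7-bis(methoxymethoxy)-2,3-dihydro-4H-chromen-4-one | COc1cc(OCOC)ccc1[C@@H]1CC(=O)c2c(OCOC)cc(OCOC)c(C[C@@H](CC=C(C)C)[C@@H](C)CO[Si](C)(C)C(C)(C)C)c2O1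
F8 | step 2 | (S)-2-[4-(tert-butyldimethylsilyloxy)-2-methoxyphenyl]-2,3-dihydro-4H-pyran-4-one | COc1cc(O[Si](C)(C)C(C)(C)C)ccc1[C@@H]1CC(=O)C=CO1
F9 | step 2 | (S,E)-5-[4-(tert-butyldimethylsilyloxy)-2-methoxyphenyl]-5-hydroxy-1-(pyrrolidin-1-yl)pent-1-en-3-one | COc1cc(O[Si](C)(C)C(C)(C)C)ccc1[C@@H](O)CC(=O)/C=C/N1CCCC1
F10 | step 2 | (S)-2-bromo-5-[4-(tert-butyldimethylsilyloxy)-2-methoxyphenyl]-5-hydroxy-1-(pyrrolidin-1-yl)pent-1-en-3-one | COc1cc(O[Si](C)(C)C(C)(C)C)ccc1[C@@H](O)CC(=O)C(Br)=CN1CCCC1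
F11 | step 9 | (4S,5R)-6-(tert-butyldimethylsilyloxy)-5-methyl-4-(3-methylbut-2-en-1-yl)hexanenitrile | N#CCC[C@@H](CC=C(C)C)[C@@H](C)CO[Si](C)(C)C(C)(C)C
F12 | step 9 | methyl (2Z,6S,7R)-3-amino-8-(tert-butyldimethylsilyloxy)-7-methyl-6-(3-methylbut-2-en-1-yl)oct-2-enoate | COC(=O)/C=C(\N)CC[C@@H](CC=C(C)C)[C@@H](C)CO[Si](C)(C)C(C)(C)C
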